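**Retrosynthetic overview**
1. Target ⇐ its hepta-O-benzyl ether (global debenzylation last).
2. Ring A (the dihydrobenzofuran that carries the styryl arm: O1, C2, C3, C3a, C7a) ⇐ one-flask union of three pieces: ring-B aryllithium + O-Boc salicylaldehyde made from resveratrol (C3–C5' bond), then o-quinone methide + chiral benzylic sulfonium ylide (C2–C3 bond, then the O1–C2 bond, which closes the ring).
3. Enabling feature: C3 is benzylic to the resorcinol ring and ortho to the O1-bearing C7a (para to the C6 oxygen), so O1=C7a–C3a=C3 can exist as an o-quinone methide (electrophilic C3, nucleophilic O1); C2 carries a p-oxygenated aryl group, so it can be delivered as a sulfonium ylide carbon that acts first as nucleophile, then as electrophile.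
4. Ring-B fragment (5-bromo-2,3-dihydrobenzofuran) ⇐ Rh-catalysed 1,5 C–H insertion of a diaryl carbene (C2'–C3' bond) on a benzophenone hydrazone from 3-benzyloxy-5-bromosalicylaldehyde, then C2' epimerisation to trans.
5. Ring order: dihydrofuran of ring B (catalyst control, 2R,3R) → dihydrofuran of ring A (reagent control, 2S,3S); the two units need opposite absolute sense and are set independently.

Key step: step 13

Assumption: the ylide from the (1R,4R,5R)-sulfide is taken to give the (2S,3S) ring A and Rh2(R-PTAD)4 the (3R) centre of ring B; if either sense of induction is the opposite, the antipodal reagent is used with nothing else changed; the five starting materials are treated as commercial.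

Ring A = the dihydrobenzofuran with the styryl group (unprimed locants); ring B = the second dihydrobenzofuran (primed locants).

Step 1
Reactants: 1 trans-resveratrol
Product: 2 (E)-3,5,4'-tris(benzyloxy)stilbene
Conditions: BnBr, K2CO3, DMF, 60 °C
Reagents that add atoms: benzyl bromide, BrCc1ccccc1
Why: Williamson etherification of the three phenols is routine for resveratrol and creates no stereocentre.

Step 2
Reactants: 2 (E)-3,5,4'-tris(benzyloxy)stilbene
Product: 3 2,4-bis(benzyloxy)-6-[(E)-2-(4-benzyloxyphenyl)ethenyl]benzaldehyde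
Conditions: POCl3, DMF, 0 → 60 °C; then ice/H2O
Reagents that add atoms: N,N-dimethylformamide, CN(C)C=O; water, O
Why: Vilsmeier–Haack formylation should occur on the 1,3-dialkoxy ring ortho to the styryl group and para to a benzyloxy group (the site between the two ethers is more hindered and the stilbene alkene is far less nucleophilic), as known for 3,5-dialkoxystilbenes.

Step 3
Reactants: 3 2,4-bis(benzyloxy)-6-[(E)-2-(4-benzyloxyphenyl)ethenyl]benzaldehyde
Product: 4 4-(benzyloxy)-2-[(E)-2-(4-benzyloxyphenyl)ethenyl]-6-hydroxybenzaldehyde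
Conditions: MgBr2·OEt2, toluene/Et2O, 80 °C; then 1 M HCl
Reagents that add atoms: none
Why: Chelation of Mg(II) between the formyl oxygen and the ortho benzyloxy oxygen activates only that ether toward bromide attack (selective ortho-debenzylation), leaving the remote benzyl ethers and the stilbene untouched.

Step 4
Reactants: 4 4-(benzyloxy)-2-[(E)-2-(4-benzyloxyphenyl)ethenyl]-6-hydroxybenzaldehyde
Product: 5 5-(benzyloxy)-3-[(E)-2-(4-benzyloxyphenyl)ethenyl]-2-formylphenyl tert-butyl carbonate
Conditions: Boc2O, DMAP (cat.), i-Pr2NEt (cat.), THF, 0 °C → rt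
Reagents that add atoms: di-tert-butyl dicarbonate, CC(C)(C)OC(=O)OC(=O)OC(C)(C)C
Why: DMAP-catalysed O-acylation gives the aryl tert-butyl carbonate that later serves as the traceless trigger for o-quinone methide formation; the aldehyde is unaffected.

Step 5
Reactants: 6 3-(benzyloxy)-2-hydroxybenzaldehyde
Product: 7 3-(benzyloxy)-5-bromo-2-hydroxybenzaldehyde
Conditions: NBS, MeCN, 0 °C → rt
Reagents that add atoms: N-bromosuccinimide, O=C1CCC(=O)N1Br
Why: Electrophilic aromatic bromination is directed para to the free hydroxyl and meta to the formyl group, as for o-vanillin, so only C5 should react.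

Step 6
Reactants: 7 3-(benzyloxy)-5-bromo-2-hydroxybenzaldehyde; 8 4-(benzyloxy)benzyl bromide
Product: 9 3-(benzyloxy)-2-{[4-(benzyloxy)benzyl]oxy}-5-bromobenzaldehyde
Conditions: K2CO3, DMF, 50 °C
Reagents that add atoms: none
Why: Williamson O-alkylation of the phenoxide installs the ArCH2–O group whose benzylic C–H bond is used in step 10.

Step 7
Reactants: 9 3-(benzyloxy)-2-{[4-(benzyloxy)benzyl]oxy}-5-bromobenzaldehyde; 10 1,3-bis(benzyloxy)-5-bromobenzene
Product: 12 [3-(benzyloxy)-2-{[4-(benzyloxy)benzyl]oxy}-5-bromophenyl][3,5-bis(benzyloxy)phenyl]methanol (racemic), via arylmagnesium bromide 11 (not isolated)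
Conditions: Mg, THF, 50 °C (10 → 11); then 9, THF, −20 → 0 °C; H2O
Reagents that add atoms: none
Why: Grignard addition to the aldehyde at low temperature tolerates the aryl bromide; the carbinol centre is formed without control and is removed in step 8.

Step 8
Reactants: 12 [3-(benzyloxy)-2-{[4-(benzyloxy)benzyl]oxy}-5-bromophenyl][3,5-bis(benzyloxy)phenyl]methanol
Product: 13 [3-(benzyloxy)-2-{[4-(benzyloxy)benzyl]oxy}-5-bromophenyl][3,5-bis(benzyloxy)phenyl]methanone
Conditions: activated MnO2, CH2Cl2, rt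
Reagents that add atoms: none
Why: MnO2 oxidation of the doubly benzylic alcohol gives the benzophenone without touching benzyl ethers or the aryl bromide.

Step 9
Reactants: 13 [3-(benzyloxy)-2-{[4-(benzyloxy)benzyl]oxy}-5-bromophenyl][3,5-bis(benzyloxy)phenyl]methanone
Product: 14 hydrazone of ketone 13 (E/Z mixture)
Conditions: N2H4·H2O (excess), AcOH (cat.), EtOH, 80 °C
Reagents that add atoms: hydrazine (as hydrate), NN
Why: Condensation of the diaryl ketone with excess hydrazine gives the free hydrazone needed for diazo generation; its geometry is irrelevant.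

Step 10
Reactants: 14 hydrazone of ketone 13
Product: 16 (2S,3R)-7-(benzyloxy)-2-[4-(benzyloxy)phenyl]-3-[3,5-bis(benzyloxy)phenyl]-5-bromo-2,3-dihydro-1-benzofuran (cis), via diaryldiazomethane 15 (not isolated)
Conditions: MnO2, CH2Cl2, 0 °C, filter; then Rh2(R-PTAD)4 (1 mol %), CH2Cl2, 0 °C
Reagents that add atoms: none
Why: MnO2 dehydrogenates the hydrazone to diazo compound 15, and the chiral Rh(II) carboxylate converts it into a donor/donor carbene that inserts into the proximal benzylic ether C–H bond (intramolecular 1,5 C–H insertion, known for 2,3-diaryl-dihydrobenzofurans); the catalyst sets C3' (R) and the concerted insertion delivers the cis C2' centre.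

Step 11
Reactants: 16 (2S,3R)-cis-dihydrobenzofuran bromide
Product: 17 (2R,3R)-7-(benzyloxy)-2-[4-(benzyloxy)phenyl]-3-[3,5-bis(benzyloxy)phenyl]-5-bromo-2,3-dihydro-1-benzofuran (trans)
Conditions: TFA, CH2Cl2, 0 °C → rt
Reagents that add atoms: none
Why: Acid reversibly ionises the C2'–O bond (p-alkoxybenzylic cation) and re-closure gives the thermodynamically preferred trans isomer (acid-catalysed epimerisation), so C2' becomes R while C3' is untouched.

Step 12
Reactants: 18 (1R,4R,5R)-isothiocineole; 8 4-(benzyloxy)benzyl bromide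
Product: 19 (1R,4R,5R)-6-[4-(benzyloxy)benzyl]-4,7,7-trimethyl-6-thiabicyclo[3.2.1]octan-6-ium triflate
Conditions: LiOTf, CH2Cl2/H2O, rt
Reagents that add atoms: lithium triflate, [Li+].[O-]S(=O)(=O)C(F)(F)F
Why: S-Alkylation of the bicyclic sulfide on its exposed lone pair with bromide-to-triflate exchange should give the sulfonium salt as a single diastereomer at sulfur, the standard route to isothiocineole benzylsulfonium salts.

Step 13
Reactants: 17 (2R,3R)-trans-dihydrobenzofuran bromide; 5 O-Boc salicylaldehyde; 19 chiral sulfonium triflate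
Product: 26 hepta-O-benzyl ether of the target (ring A 2S,3S; ring B 2R,3R), via aryllithium 20 (not isolated), via lithium alkoxide 21 (not isolated), via phenoxide carbonate 22 (not isolated), via o-quinone methide 23 (not isolated), via sulfonium ylide 24 (not isolated), via betaine 25 (not isolated)
Conditions: 17, n-BuLi, THF, −78 °C; then 5, −78 °C; MgBr2·OEt2, −78 → −40 °C; then ylide 24 (from 19, LiHMDS, THF, −78 °C), −78 → 0 °C; aq. work-up
Reagents that add atoms: none
Why: Proposed new method: Aryllithium 20 adds to the formyl group of 5 (at −78 °C faster than attack on the aryl carbonate) to give alkoxide 21, which takes over the Boc group through a six-membered transition state (phenoxide 22); Mg(II)-assisted loss of tert-butyl carbonate then unveils o-quinone methide 23, ylide 24 adds 1,4 to its exocyclic carbon (C2–C3 bond, driven by rearomatisation), and the phenoxide of betaine 25 displaces the sulfide from C2, which forms the O1–C2 bond and closes ring A in a 5-exo-tet SN2 step. The closest known reactions are the generation of o-quinone methides from O-Boc salicylaldehydes and organolithium reagents, the base-mediated [4+1] annulation of o-quinone methides with sulfonium ylides to trans-2,3-dihydrobenzofurans, and the epoxidations, aziridinations and cyclopropanations with isothiocineole-derived benzylsulfonium ylides; their merger in one flask with a chiral benzylic ylide has not been shown. The bicyclic sulfide fixes the ylide conformation and leaves one face of the ylide carbon open, which sets C2 (after inversion in the closure), and the usual antiperiplanar approach to the acceptor, whose exocyclic aryl group is held in one geometry by A(1,3) strain with the C4 styryl group, sets C3, so the trans-(2S,3S) ring should result under reagent control with no bias from the remote ring-B centres. If the closure turns SN1-like at the p-alkoxybenzylic C2, the trans ring is still expected because it is the thermodynamic isomer and C3 is already fixed. The step needs 1,2-addition to CHO rather than to the carbonate (secured at −78 °C), ylide attack at C3 rather than at the styryl terminus (only C3 attack restores the arene), and O- rather than C-alkylation in the closure (the phenoxide oxygen is the only nucleophile placed for a five-membered ring).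

Step 14
Reactants: 26 hepta-O-benzyl ether of the target
Product: 27 target, (2S,3S)-3-[(2R,3R)-3-(3,5-dihydroxyphenyl)-7-hydroxy-2-(4-hydroxyphenyl)-2,3-dihydro-1-benzofuran-5-yl]-2-(4-hydroxyphenyl)-4-[(E)-2-(4-hydroxyphenyl)ethenyl]-2,3-dihydro-1-benzofuran-6-ol
Conditions: BCl3, pentamethylbenzene, CH2Cl2, −78 °C; then MeOH, H2O
Reagents that add atoms: none
Why: Lewis-acid debenzylation with pentamethylbenzene as benzyl-cation scavenger should cleave all seven aryl benzyl ethers at −78 °C without reducing the stilbene; the intermediate aryloxyboron species are poor donors, which should protect the stilbene from protonation, and no stereocentre is touched because both rings are already the thermodynamic trans isomers.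

**Compound list**
1 | trans-resveratrol | Oc1ccc(/C=C/c2cc(O)cc(O)c2)cc1 | starting material
2 | (E)-3,5,4'-tris(benzyloxy)stilbene | c1ccccc1COc1ccc(/C=C/c2cc(OCc3ccccc3)cc(OCc3ccccc3)c2)cc1 | intermediate
3 | 2,4-bis(benzyloxy)-6-[(E)-2-(4-benzyloxyphenyl)ethenyl]benzaldehyde | O=Cc1c(OCc2ccccc2)cc(OCc2ccccc2)cc1/C=C/c1ccc(OCc2ccccc2)cc1 | intermediate
4 | 4-(benzyloxy)-2-[(E)-2-(4-benzyloxyphenyl)ethenyl]-6-hydroxybenzaldehyde | O=Cc1c(O)cc(OCc2ccccc2)cc1/C=C/c1ccc(OCc2ccccc2)cc1 | intermediate
5 | 5-(benzyloxy)-3-[(E)-2-(4-benzyloxyphenyl)ethenyl]-2-formylphenyl tert-butyl carbonate | O=Cc1c(OC(=O)OC(C)(C)C)cc(OCc2ccccc2)cc1/C=C/c1ccc(OCc2ccccc2)cc1 | intermediate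
6 | 3-(benzyloxy)-2-hydroxybenzaldehyde | O=Cc1cccc(OCc2ccccc2)c1O | starting material
7 | 3-(benzyloxy)-5-bromo-2-hydroxybenzaldehyde | O=Cc1cc(Br)cc(OCc2ccccc2)c1O | intermediate
8 | 4-(benzyloxy)benzyl bromide | BrCc1ccc(OCc2ccccc2)cc1 | starting material
9 | 3-(benzyloxy)-2-{[4-(benzyloxy)benzyl]oxy}-5-bromobenzaldehyde | O=Cc1cc(Br)cc(OCc2ccccc2)c1OCc1ccc(OCc2ccccc2)cc1 | intermediate
10 | 1,3-bis(benzyloxy)-5-bromobenzene | Brc1cc(OCc2ccccc2)cc(OCc2ccccc2)c1 | starting material
11 | [3,5-bis(benzyloxy)phenyl]magnesium bromide | Br[Mg]c1cc(OCc2ccccc2)cc(OCc2ccccc2)c1 | intermediate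
12 | [3-(benzyloxy)-2-{[4-(benzyloxy)benzyl]oxy}-5-bromophenyl][3,5-bis(benzyloxy)phenyl]methanol (racemic) | OC(c1cc(OCc2ccccc2)cc(OCc2ccccc2)c1)c1cc(Br)cc(OCc2ccccc2)c1OCc1ccc(OCc2ccccc2)cc1 | intermediate
13 | [3-(benzyloxy)-2-{[4-(benzyloxy)benzyl]oxy}-5-bromophenyl][3,5-bis(benzyloxy)phenyl]methanone | O=C(c1cc(OCc2ccccc2)cc(OCc2ccccc2)c1)c1cc(Br)cc(OCc2ccccc2)c1OCc1ccc(OCc2ccccc2)cc1 | intermediate
14 | hydrazone of 13 (E/Z mixture) | NN=C(c1cc(OCc2ccccc2)cc(OCc2ccccc2)c1)c1cc(Br)cc(OCc2ccccc2)c1OCc1ccc(OCc2ccccc2)cc1 | intermediate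
15 | diaryldiazomethane from 14 | [N-]=[N+]=C(c1cc(OCc2ccccc2)cc(OCc2ccccc2)c1)c1cc(Br)cc(OCc2ccccc2)c1OCc1ccc(OCc2ccccc2)cc1 | intermediate
16 | (2S,3R)-7-(benzyloxy)-2-[4-(benzyloxy)phenyl]-3-[3,5-bis(benzyloxy)phenyl]-5-bromo-2,3-dihydro-1-benzofuran (cis) | Brc1cc(OCc2ccccc2)c2c(c1)[C@@H](c1cc(OCc3ccccc3)cc(OCc3ccccc3)c1)[C@@H](c1ccc(OCc3ccccc3)cc1)O2 | intermediate
17 | (2R,3R)-7-(benzyloxy)-2-[4-(benzyloxy)phenyl]-3-[3,5-bis(benzyloxy)phenyl]-5-bromo-2,3-dihydro-1-benzofuran (trans) | Brc1cc(OCc2ccccc2)c2c(c1)[C@@H](c1cc(OCc3ccccc3)cc(OCc3ccccc3)c1)[C@H](c1ccc(OCc3ccccc3)cc1)O2 | intermediate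
18 | (1R,4R,5R)-isothiocineole (4,7,7-trimethyl-6-thiabicyclo[3.2.1]octane) | C[C@@H]1CC[C@@H]2C[C@H]1SC2(C)C | starting material
19 | (1R,4R,5R)-6-[4-(benzyloxy)benzyl]-4,7,7-trimethyl-6-thiabicyclo[3.2.1]octan-6-ium triflate (one diastereomer at sulfur, configuration as formed) | C[C@@H]1CC[C@@H]2C[C@H]1[S+](Cc1ccc(OCc3ccccc3)cc1)C2(C)C.[O-]S(=O)(=O)C(F)(F)F | intermediate
20 | ring-B aryllithium (5-lithio analogue of 17) | [Li]c1cc(OCc2ccccc2)c2c(c1)[C@@H](c1cc(OCc3ccccc3)cc(OCc3ccccc3)c1)[C@H](c1ccc(OCc3ccccc3)cc1)O2 | intermediate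
21 | lithium alkoxide adduct of 20 and 5 (carbinol epimers) | [Li+].[O-]C(c1c(OC(=O)OC(C)(C)C)cc(OCc2ccccc2)cc1/C=C/c1ccc(OCc2ccccc2)cc1)c1cc(OCc2ccccc2)c2c(c1)[C@@H](c1cc(OCc3ccccc3)cc(OCc3ccccc3)c1)[C@H](c1ccc(OCc3ccccc3)cc1)O2 | intermediate
22 | lithium phenoxide with benzylic tert-butyl carbonate (after Boc shift) | [Li+].[O-]c1cc(OCc2ccccc2)cc(/C=C/c2ccc(OCc3ccccc3)cc2)c1C(OC(=O)OC(C)(C)C)c1cc(OCc2ccccc2)c2c(c1)[C@@H](c1cc(OCc3ccccc3)cc(OCc3ccccc3)c1)[C@H](c1ccc(OCc3ccccc3)cc1)O2 | intermediate
23 | ring-A o-quinone methide (exocyclic geometry not fixed in the SMILES) | O=C1C=C(OCc2ccccc2)C=C(/C=C/c2ccc(OCc3ccccc3)cc2)C1=Cc1cc(OCc2ccccc2)c2c(c1)[C@@H](c1cc(OCc3ccccc3)cc(OCc3ccccc3)c1)[C@H](c1ccc(OCc3ccccc3)cc1)O2 | intermediate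
24 | sulfonium ylide from 19 | C[C@@H]1CC[C@@H]2C[C@H]1[S+]([CH-]c1ccc(OCc3ccccc3)cc1)C2(C)C | intermediate
25 | betaine (phenoxide/sulfonium) from 23 and 24 | C[C@@H]1CC[C@@H]2C[C@H]1[S+](C2(C)C)[C@@H](c1ccc(OCc3ccccc3)cc1)[C@@H](c1cc(OCc3ccccc3)c3c(c1)[C@@H](c1cc(OCc4ccccc4)cc(OCc4ccccc4)c1)[C@H](c1ccc(OCc4ccccc4)cc1)O3)c1c([O-])cc(OCc3ccccc3)cc1/C=C/c1ccc(OCc3ccccc3)cc1 | intermediate
26 | (2S,3S)-6-(benzyloxy)-3-{(2R,3R)-7-(benzyloxy)-2-[4-(benzyloxy)phenyl]-3-[3,5-bis(benzyloxy)phenyl]-2,3-dihydro-1-benzofuran-5-yl}-2-[4-(benzyloxy)phenyl]-4-[(E)-2-(4-benzyloxyphenyl)ethenyl]-2,3-dihydro-1-benzofuran | c1ccccc1COc1ccc(/C=C/c2cc(OCc5ccccc5)cc3c2[C@H](c2cc(OCc5ccccc5)c4c(c2)[C@@H](c2cc(OCc5ccccc5)cc(OCc5ccccc5)c2)[C@H](c2ccc(OCc5ccccc5)cc2)O4)[C@@H](c2ccc(OCc5ccccc5)cc2)O3)cc1 | intermediate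
27 | (2S,3S)-3-[(2R,3R)-3-(3,5-dihydroxyphenyl)-7-hydroxy-2-(4-hydroxyphenyl)-2,3-dihydro-1-benzofuran-5-yl]-2-(4-hydroxyphenyl)-4-[(E)-2-(4-hydroxyphenyl)ethenyl]-2,3-dihydro-1-benzofuran-6-ol | Oc1ccc(/C=C/c2cc(O)cc3c2[C@H](c2cc(O)c4c(c2)[C@@H](c2cc(O)cc(O)c2)[C@H](c2ccc(O)cc2)O4)[C@@H](c2ccc(O)cc2)O3)cc1 | target

**Totals and risks**
Total steps: 14. Longest linear sequence: 9 steps (5, 6, 7, 8, 9, 10, 11, 13, 14).

Steps most likely to fail:

1. Step 13 (the labelled step). The ylide or the o-quinone methide may decay (ylide rearrangement, quinone methide dimerisation, elimination of the sulfide from the betaine) before productive union, or facial and relative control in the C–C bond-forming addition may be insufficient. Fallback with known chemistry, stepwise and with stereocontrol replaced by separation; it sets out from 17 and 4 and comes back at 26. Bromide 17 is lithiated (n-BuLi, THF, −78 °C) and added to the sodium phenoxide of 4 (NaH, THF) to give the o-hydroxybenzhydrol F1 as a mixture of carbinol epimers. Treatment with p-toluenesulfinic acid in CH2Cl2 at rt converts it into the bench-stable o-quinone methide precursor, the p-tolyl sulfone F2. Separately, 8 and tetrahydrothiophene give the achiral salt 1-[4-(benzyloxy)benzyl]tetrahydrothiophenium bromide F3. Sulfone F2, salt F3 and Cs2CO3 in CH2Cl2 (the established base-mediated [4+1] annulation of sulfone-derived o-quinone methides with sulfonium ylides) should give both trans ring-A isomers, 26 and its (2R,3R)-ring-A diastereomer F4. Because ring B is already enantiopure these are diastereomers and are separated by preparative HPLC to return 26.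

2. Step 10. Oxidation of the hindered hydrazone may be slow or give azine, and the extra ortho benzyloxy group may erode enantio- or diastereoselectivity of the insertion. Fallback that changes the ring-forming bond set; it sets out from 7 and comes back at 17. Aldehyde 7 is converted (Boc2O, DMAP) into 2-(benzyloxy)-4-bromo-6-formylphenyl tert-butyl carbonate F5. The antipodal sulfonium triflate F6 is made from commercial (1S,4S,5S)-isothiocineole, 8 and LiOTf. Grignard reagent 11 is added to F5 at −78 °C; the magnesium alkoxide should undergo Boc shift and elimination on warming to give the ring-B o-quinone methide F7. This is intercepted by the ylide from F6 (LiHMDS, THF, −78 → 0 °C) to give trans-(2R,3R) bromide 17 directly, without steps 6–11. This fallback rests on the same annulation as the key step and is only as secure as that step.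

3. Step 14. During sevenfold debenzylation the Lewis acid may induce Friedel–Crafts cyclisation of the electron-rich stilbene onto ring B or ionise the benzylic C–O bonds. Fallback that removes the sensitive 4-oxystilbene before the acid step; it sets out from 26 and comes back at 27. Ethenolysis of 26 (second-generation Ru–NHC metathesis catalyst, ethylene, toluene, 60 °C) should give the 4-vinyl hexabenzyl ether F8, whose vinyl group on the meta-dioxygenated ring is not prone to protonation. BCl3/pentamethylbenzene at −78 °C then gives the 4-vinyl hexaphenol F9. Cross-metathesis of F9 with 4-acetoxystyrene (same catalyst, E-selective) gives the 4'-O-acetyl target F10, and K2CO3/MeOH at 0 °C under N2 removes the acetate to give 27.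

**Further compounds**
F1 | step 13 | {4-(benzyloxy)-2-[(E)-2-(4-benzyloxyphenyl)ethenyl]-6-hydroxyphenyl}[(2R,3R)-ring-B-5-yl]methanol (carbinol epimers) | Oc1cc(OCc2ccccc2)cc(/C=C/c2ccc(OCc3ccccc3)cc2)c1C(O)c1cc(OCc2ccccc2)c2c(c1)[C@@H](c1cc(OCc3ccccc3)cc(OCc3ccccc3)c1)[C@H](c1ccc(OCc3ccccc3)cc1)O2
F2 | step 13 | p-tolyl sulfone from F1 (sulfonyl in place of the carbinol OH) | Oc1cc(OCc2ccccc2)cc(/C=C/c2ccc(OCc3ccccc3)cc2)c1C(c1cc(OCc2ccccc2)c2c(c1)[C@@H](c1cc(OCc3ccccc3)cc(OCc3ccccc3)c1)[C@H](c1ccc(OCc3ccccc3)cc1)O2)S(=O)(=O)c1ccc(C)cc1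
F3 | step 13 | 1-[4-(benzyloxy)benzyl]tetrahydrothiophenium bromide | [Br-].c1ccccc1COc1ccc(C[S+]2CCCC2)cc1
F4 | step 13 | (2R,3R)-ring-A diastereomer of 26 | c1ccccc1COc1ccc(/C=C/c2cc(OCc5ccccc5)cc3c2[C@@H](c2cc(OCc5ccccc5)c4c(c2)[C@@H](c2cc(OCc5ccccc5)cc(OCc5ccccc5)c2)[C@H](c2ccc(OCc5ccccc5)cc2)O4)[C@H](c2ccc(OCc5ccccc5)cc2)O3)cc1
F5 | step 10 | 2-(benzyloxy)-4-bromo-6-formylphenyl tert-butyl carbonate | O=Cc1cc(Br)cc(OCc2ccccc2)c1OC(=O)OC(C)(C)C
F6 | step 10 | (1S,4S,5S)-6-[4-(benzyloxy)benzyl]-4,7,7-trimethyl-6-thiabicyclo[3.2.1]octan-6-ium triflate | C[C@H]1CC[C@H]2C[C@@H]1[S+](Cc1ccc(OCc3ccccc3)cc1)C2(C)C.[O-]S(=O)(=O)C(F)(F)F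
F7 | step 10 | ring-B o-quinone methide, 2-(benzyloxy)-4-bromo-6-[3,5-bis(benzyloxy)benzylidene]cyclohexa-2,4-dien-1-one | O=C1C(OCc2ccccc2)=CC(Br)=CC1=Cc1cc(OCc2ccccc2)cc(OCc2ccccc2)c1
F8 | step 14 | 4-vinyl analogue of 26 (hexabenzyl ether) | C=Cc1cc(OCc5ccccc5)cc2c1[C@H](c1cc(OCc5ccccc5)c4c(c1)[C@@H](c1cc(OCc5ccccc5)cc(OCc5ccccc5)c1)[C@H](c1ccc(OCc5ccccc5)cc1)O4)[C@@H](c1ccc(OCc5ccccc5)cc1)O2
F9 | step 14 | 4-vinyl hexaphenol | C=Cc1cc(O)cc2c1[C@H](c1cc(O)c4c(c1)[C@@H](c1cc(O)cc(O)c1)[C@H](c1ccc(O)cc1)O4)[C@@H](c1ccc(O)cc1)O2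
F10 | step 14 | 4'-O-acetyl target | CC(=O)Oc1ccc(/C=C/c2cc(O)cc3c2[C@H](c2cc(O)c4c(c2)[C@@H](c2cc(O)cc(O)c2)[C@H](c2ccc(O)cc2)O4)[C@@H](c2ccc(O)cc2)O3)cc1
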